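The data were computed from invented constants; scatter was added.

**Slow stop.** Slowness in a flask can mean short supply or a dying worker, and the winter flask, the one asked about, lets you tell which.

| setting | winter | midnight | flask |
|---|---|---|---|
| starting material | 1 M | 1 M | 1.0 M |
| reagent | 1.1 M | 1.1 M | 1.10 M |
| second substrate | 0.20 M | 0.30 M | 0.200 M |
| free catalyst | 10 mM | 10 mM | 10 mM |
| remark | the very flask that is asked about, followed so far | run made earlier |  |
| time |  |  | 40 h |

- winter (time / h: target / %, starting material / %): 2.00: 21.9, 77.4; 3.00: 25.1, 75.4; 5.00: 28.8, 71.5; 8.00: 32.3, 66.8; 15.0: 37.4, 62.4; 25.0: 38.0, 62.5
- midnight (time / min: target / %, starting material / %): 6.00: 11.6, 88.7; 20.0: 16.6, 84.1; 30.0: 17.0, 84.0; 50.0: 17.4, 82.5; 80.0: 18.9, 80.0; 90.0: 20.9, 80.1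

(scatter of a reading: 0.5 percentage points)

- red: at 40 h take out 90 % of the target then present, then wait 40 h
- teal: at 40 h add free catalyst, 50.0 % of the amount charged, then wait 40 h
- grey: change nothing and wait 40 h more

- what is taken out of target is counted as made
- steps that have been proposed: starting material + reagent + free catalyst -> free catalyst + target; second substrate + reagent + free catalyst -> free catalyst + second product; free catalyst -> spent catalyst; reagent <-> dormant form
- additions bring no volume worth counting

* target, in percent of the starting material first charged, at 40 h
* the option that brings most further target ("none" if no option brings more than 2 percentage points) (red / teal / grey / none)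
* target present, with what was taken out counted in, in percent of the starting material first charged, after teal
* target present, with what was taken out counted in, in percent of the starting material first charged, after grey

**Two numbers.** From 15.0 h to 25.0 h the winter run gains 0.6 percentage points of target, yet 62.5 % of the starting material stands there. Even if you count the whole second substrate as spent, the balance leaves 0.520 M of reagent and dormant form together. No proposed step runs back from target, so I read the stop as free catalyst dying.

**Mean life.** In the winter run, target lies 13 points below its last reading at 3.00 h and 5.7 points below it at 8.00 h. Read as exponential decay of free catalyst, this gives a mean life of 6.12 h, a reading that carries the scatter and the falling starting material and reagent as well.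

**The reach.** Call a charge's reach the target it makes before it dies: rate times mean life. At 3.00 h the winter run had 13 points still to come, from a live share I reckon at 61.3 %. Dividing gives 21 points, the reach of a full fresh charge at that composition.

**My reckoning.** Adding what remains after 25.0 h gives 38.4 % now. At 40 h the reach left is 0.031 points, less than the 2 points margin, so grey is useless. Red is too, since taking out target alters no proposed rate. Teal brings half a charge, and the proposed rate of the target step scales with starting material and, once the fast start of the runs has passed, with the pool of reagent and dormant form (a pre-equilibrium), which I take from the same balance at both times. Those two ratios, from 3.00 h to 25.0 h, multiply to 0.664, so I reckon that teal adds 7 points, more than the margin, and ends at 45.4 %.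

**The result.** The forecast gave 38.4 %, teal, 45.5 % and 38.5 %, holding that “Fresh catalyst at half the original charge should restart the slow phase”. The winter flask gives 38.7 % now, and teal is best with 7.4 points further, reaching 46.1 %; grey gives 38.8 %.

    starting material + reagent + free catalyst → free catalyst + target (k = 0.0518 M⁻² s⁻¹)
    second substrate + reagent + free catalyst → free catalyst + second product (k = 0.121 M⁻² s⁻¹)
    free catalyst → spent catalyst (k = 3.88 × 10⁻⁵ s⁻¹)
    reagent ⇌ dormant form (K = 25.5, k = 0.00261 s⁻¹)

**Quarter charge.** Teal's reach was reckoned at 7 points and came out at 7.4 points. Rescaled by the same two ratios to a flask with no target yet, the second substrate still counted as spent, my full fresh reach becomes 39 points. The neighbouring flask holds 0.0025 M of free catalyst, a quarter of the winter charge. I reckon it takes that share of this reach and of the fast start, read as 17.0 % at 30.0 min in the midnight run, which holds more second substrate than the winter flask, and that makes 13.9 %. That neighbouring flask stands at 15.1 % after 40.0 h.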